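# Proposed total synthesis of CNP0272660.1 (compound 22)

## The problem

Target 22 is a diaryl ether of two acetate-derived rings. Ring A is a 2,4-dihydroxy-6-pentylphenoxy group (ether oxygen on C1', hydroxyls on C2' and C4', pentyl on C6'). Ring B is a benzoic acid (C1 bears CO2H) with the ether oxygen on C2, a free hydroxyl on C4 and an (S)-1-hydroxypentyl group on C6.

The ether oxygen sits between three ortho substituents (OH and pentyl on ring A, CO2H on ring B) and joins two electron-rich rings. This is the worst case for any C–O coupling of two finished arenes. Ring B is 1,2,4,6-tetrasubstituted and its two meta oxygens must be told apart: one is arylated, one is free.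

The single stereocentre is benzylic and isolated. Nothing in the molecule can control it, so it must come from the chiral pool or from a reagent. In any precursor where it is alpha to a carbonyl group it can epimerize.

The γ-hydroxy acid closes to phthalide 20 under acid or heat, and the free polyphenol is air-sensitive in base, so the last operations must be mild.

The feature that opens a short route is the substitution pattern of ring B. C1(CO2H), C2–O, C4–O and C6-alkyl are the pattern of a folded 3,5,7-triketo acid. The oxygen on C2 corresponds to the only free hydroxyl of triacetic acid lactone 7 (its O on C4). The oxygen on C4 corresponds to the pyranone ring oxygen, and the carboxyl carbon to the lactone carbonyl. Ring A can therefore be attached to an oxygen that is regiochemically unique before ring B exists.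

## Retrosynthesis

**22 to 20.** The γ-hydroxy acid is closed to phthalide 20, forming the lactone C1(=O)–O bond. Phthalide 20 masks acid and alcohol together and is the form in which the stereocentre is safest. The forward step, hydroxide opening of a five-membered lactone, also avoids direct saponification of a 2,6-disubstituted benzoate. Only a cold, weakly acidic work-up is asked of it.

**20 to 18.** The two phenols of ring A are masked as methoxymethyl ethers, the carbinol as a silyl ether and the carboxyl as a methyl ester. All three kinds of group fall in one acid solvolysis, and the freed carbinol lactonizes in the same flask. Benzyl ethers were weighed against this. They would need hydrogenolysis next to a second benzylic C–O bond at the stereocentre.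

**18 to 15 (key disconnection).** Ring B is cut at C1–C6 (retro-aldol), and the oxygen on C4 is reconnected to the ester carbonyl as an enol lactone. This gives 2-pyranone 15. The neighbouring cut, through the diaryl ether C–O bond of the finished ring, leads back to the hindered coupling. The cut chosen here removes the benzene ring itself. In 15 the three oxygens of ring B are already differentiated as aryl ether, ring oxygen and ketone. The forward reaction must open the lactone with methoxide and close the ring by a C-aldol reaction of the resulting triketo ester 16.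

**15 to 9 and 13.** The bond between the pyranone CH2 and the ketone carbonyl is cut. The 6-methyl group of 9 is the only acidic site, so its vinylogous enolate 14 can be acylated with N-methoxy-N-methylamide 13. Amide 13 brings the stereocentre ready-made. A cut one bond further out would need an α-alkoxyalkyl nucleophile. The forward step must stop at the ketone and must not epimerize the α-silyloxy centre.

**9 to 6 and 8, and 8 to 7.** The C–O bond between ring A oxygen and C4 of the pyranone is cut. In the forward direction this is an addition–elimination on vinylogous acyl bromide 8, made in one step from commodity lactone 7. The electrophilic carbon is unhindered and strongly activated, so the di-ortho-substituted phenoxide of 6 should react without a metal. This is the bond that is so hard to make between two arenes.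

**6 to 1.** Phenol 6 is olivetol 1 with an oxygen added at C4. The C–O bond is traced back to bromide 3, and from there to the bis-ether 2. Bromination of 2 goes to the position flanked by one ether and the pentyl chain, and halogen–lithium exchange with borylation and oxidation puts the oxygen there. Directed lithiation of 2 would go to the wrong carbon, between the two ethers.

**13 to 10.** The stereocentre is taken from L-norleucine 10. Diazotization gives hydroxy acid 11 with retention, and amide formation (12) and silylation give 13. No asymmetric reaction is needed, and the CIP descriptor (S) stays the same from 10 to 22.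

## Roads not taken

**Alternative 1:** the obvious cut, through the ether bond O–C2 of ring B between two finished rings.
- Forward key step: SNAr (or an Ullmann coupling of the bromo analogue) of the phenoxide of 6 on fluorophthalide A1, giving A2, then acid to 20.
- Why the chosen plan is better:
  - The nucleophile is di-ortho-substituted and the electrophile is activated by only one lactone carbonyl. The coupling would need high temperature in a dipolar solvent.
  - Under those conditions the benzylic, oxygen-bearing C3–H of the phthalide can epimerize.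
  - A1 needs its own multi-step synthesis, with fluorine, oxygen, carbonyl and side chain placed around the ring, plus an asymmetric step.
  - The chosen plan forms the same C–O bond at 60 °C on a one-step pyranone and gets the substitution of ring B from the ring construction.

**Alternative 2:** a Danheiser benzannulation.
- Cut: ring B into a two-carbon piece (C2, C3), aryl ethynyl ether A3, and a four-carbon vinylketene A5, made by Wolff rearrangement of diazo keto ester A4.
- Forward key step: [2+2] cycloaddition, 4π opening and 6π closure should give 18 directly, with unambiguous regiochemistry and no nucleophile present.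
- Why the chosen plan is better:
  - A5 must carry the ester on the ketene carbon. Such acyl ketenes can also react with ynol ethers as oxadienes, and the benzannulation is established for ketenes without this group.
  - Leaving the ester out gives a C1–H that cannot be carboxylated selectively next to the more nucleophilic ring A.
  - A4 needs about six steps including an asymmetric synthesis, and A3 needs two more steps from 6.
  - The chosen plan reaches the same 18 by ionic chemistry from 7 in fewer steps.

**Alternative 3:** the biomimetic cut. Target 22 is the hydrolysed form of a depsidone.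
- Cut: the O–C1' bond of ring A, made oxidatively.
- Forward key step: intramolecular oxidative phenol coupling of depside A6 (ring B C2–OH onto the ring A carbon para to its free OH) to depsidone A7, then lactone hydrolysis and desilylation.
- Why the chosen plan is better:
  - The oxidant must choose between two phenolic rings of similar potential and between C–O and C–C coupling.
  - The seven-membered ring must close through the disfavoured s-cis ester conformer.
  - The product is more easily oxidized than the substrate.
  - A6 needs mono-acylation of olivetol 1 with a hindered ring B acid that must itself be made separately.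

Key step: step 10

Assumption: the free γ-hydroxy acid 22 is taken to be isolable when it is liberated from its salt at about pH 3 below 5 °C; at lower pH or on warming it would close to phthalide 20.

## Route

Step 1
Reactants: 1 olivetol (5-pentylbenzene-1,3-diol)
Product: 2 1,3-bis(methoxymethoxy)-5-pentylbenzene
Conditions: MOMCl, iPr2NEt, CH2Cl2, 0 °C to rt
Reagents that add atoms: chloromethyl methyl ether, COCCl
Why: Williamson-type O-alkylation of both equivalent phenols; the acetals resist organolithium reagents and alkoxide and fall with acid at the end.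

Step 2
Reactants: 2 1,3-bis(methoxymethoxy)-5-pentylbenzene
Product: 3 2-bromo-1,5-bis(methoxymethoxy)-3-pentylbenzene
Conditions: NBS (1.0 equiv), MeCN, 0 °C
Reagents that add atoms: N-bromosuccinimide, O=C1CCC(=O)N1Br
Why: Electrophilic aromatic bromination; the position para to one ether and ortho to the pentyl group should be preferred over the more crowded carbon between the two ethers, as is usual for 5-alkylresorcinol diethers.

Step 3
Reactants: 3 2-bromo-1,5-bis(methoxymethoxy)-3-pentylbenzene
Product: 6 2,4-bis(methoxymethoxy)-6-pentylphenol, via aryllithium 4 (not isolated), via dimethyl arylboronate 5 (not isolated)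
Conditions: n-BuLi, THF, −78 °C; B(OMe)3, −78 to 0 °C; H2O2, aq NaOH, 0 °C to rt
Reagents that add atoms: hydrogen peroxide, OO
Why: Bromine–lithium exchange is faster than ortho-metalation at −78 °C and fixes the site; borylation and oxidative 1,2-aryl migration from boron to oxygen put the hydroxyl on the same carbon.

Step 4
Reactants: 7 triacetic acid lactone (4-hydroxy-6-methyl-2H-pyran-2-one)
Product: 8 4-bromo-6-methyl-2H-pyran-2-one
Conditions: Bu4NBr, P2O5, toluene, 100 °C
Reagents that add atoms: tetrabutylammonium bromide, CCCC[N+](CCCC)(CCCC)CCCC.[Br-]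
Why: The vinylogous acid is activated as a phosphate and replaced by bromide through addition–elimination; 7 has only one hydroxyl, so there is no regiochemical question.

Step 5
Reactants: 6 2,4-bis(methoxymethoxy)-6-pentylphenol; 8 4-bromo-6-methyl-2H-pyran-2-one
Product: 9 4-[2,4-bis(methoxymethoxy)-6-pentylphenoxy]-6-methyl-2H-pyran-2-one
Conditions: K2CO3, DMF, 60 °C, argon
Reagents that add atoms: none
Why: Addition–elimination of the phenoxide at C4 of a vinylogous acyl bromide; the electrophilic carbon is unhindered and activated by the lactone carbonyl, so the two ortho substituents of 6 should matter little and no metal catalyst is needed.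

Step 6
Reactants: 10 L-norleucine ((2S)-2-aminohexanoic acid)
Product: 11 (2S)-2-hydroxyhexanoic acid
Conditions: NaNO2, 1 M H2SO4, 0 °C to rt
Reagents that add atoms: water, O
Why: Diazotization of an α-amino acid; the carboxylate displaces N2 to an α-lactone which water opens, so two inversions give net retention and the (S) centre of 22 is fixed here.

Step 7
Reactants: 11 (2S)-2-hydroxyhexanoic acid
Product: 12 (2S)-2-hydroxy-N-methoxy-N-methylhexanamide
Conditions: MeNHOMe·HCl, EDC·HCl, HOBt, N-methylmorpholine, CH2Cl2, 0 °C to rt
Reagents that add atoms: N,O-dimethylhydroxylamine hydrochloride, CNOC.Cl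
Why: Carbodiimide amide coupling through the hydroxybenzotriazole ester; the amine should outrun the secondary hydroxyl, and α-oxygenated acids do not racemize by this pathway.

Step 8
Reactants: 12 (2S)-2-hydroxy-N-methoxy-N-methylhexanamide
Product: 13 (2S)-2-[(tert-butyldimethylsilyl)oxy]-N-methoxy-N-methylhexanamide
Conditions: TBSCl, imidazole, DMF, rt
Reagents that add atoms: tert-butyldimethylsilyl chloride, CC(C)(C)[Si](C)(C)Cl
Why: Standard silylation of a secondary alcohol; the silyl ether survives amide base and methoxide and is removed by acid together with the acetals.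

Step 9
Reactants: 9 4-[2,4-bis(methoxymethoxy)-6-pentylphenoxy]-6-methyl-2H-pyran-2-one; 13 (2S)-2-[(tert-butyldimethylsilyl)oxy]-N-methoxy-N-methylhexanamide
Product: 15 4-[2,4-bis(methoxymethoxy)-6-pentylphenoxy]-6-[(3S)-3-[(tert-butyldimethylsilyl)oxy]-2-oxoheptyl]-2H-pyran-2-one, via lithiated pyranone 14 (not isolated)
Conditions: LiN(iPr)2, THF, −78 °C; then 13, −78 to −30 °C; aq NH4Cl
Reagents that add atoms: none
Why: Deprotonation of the 6-methyl group gives the vinylogous lactone enolate 14, as with 4-methoxy-6-methyl-2-pyranone; acylation by the N-methoxy-N-methylamide stops at the chelated tetrahedral adduct, so the ketone appears only on quench and the α-silyloxy centre is not exposed to base as a ketone.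

Step 10
Reactants: 15 4-[2,4-bis(methoxymethoxy)-6-pentylphenoxy]-6-[(3S)-3-[(tert-butyldimethylsilyl)oxy]-2-oxoheptyl]-2H-pyran-2-one
Product: 18 methyl 2-[2,4-bis(methoxymethoxy)-6-pentylphenoxy]-6-[(1S)-1-[(tert-butyldimethylsilyl)oxy]pentyl]-4-hydroxybenzoate, via ring-opened triketo ester 16 (not isolated), via aldol adduct 17 (not isolated)
Conditions: NaOMe, MeOH, 0 °C to rt; AcOH quench
Reagents that add atoms: sodium methoxide, [Na+].[O-]C
Why: Methoxide opens the enol lactone of 15 at C2 by acyl substitution (the leaving group is the enolate of a 1,3-diketone) to give 16, a 3,5,7-triketo ester (chain numbered from the ester carbon C1 to the carbinol C8) whose C3 oxygen is fixed as the aryl enol ether. Deprotonation of 16 at C4 gives a vinylogous ester enolate whose C2 adds to the C7 ketone in a 6-exo-trig aldol closure (6-(enolexo)-exo-trig) to 17; E1cB loss of water and enolization of the C5 ketone then aromatize irreversibly to the phenoxide of 18. The closest known reaction type is the biomimetic aldol aromatization of 3,5,7-triketo esters and of their pyranone-masked forms, 6-(2-oxoalkyl)-4-hydroxy- and 4-methoxy-2-pyranones, to 2,4-dioxygenated 6-alkylbenzoates. No lasting stereocentre is created: the two sp3 ring centres of 17 are erased on aromatization, and the existing centre at C8 is kept because the neighbouring 1,3-dicarbonyl methylene is far more acidic and is deprotonated first, and because C7 stops being a carbonyl in the ring closure. The step needs C-aldol closure onto C7 rather than Claisen closure of C6 onto the ester, O-cyclization to a 4-pyranone, or displacement of the aryloxide by methoxide; in its favour, the ester is a vinylogous carbonate and a poor acyl acceptor, the ketone is activated by its α-silyloxy group, a sodium base avoids the magnesium chelation that favours the Claisen mode, and the enol-lactone carbonyl is the most reactive electrophilic site of 15. Regiochemistry is not in question: the oxygen on C2 of ring B can only be the one that 9 carried on C4, the new free hydroxyl on C4 is the former ring oxygen, and the ester carbon is the former lactone carbonyl.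

Step 11
Reactants: 18 methyl 2-[2,4-bis(methoxymethoxy)-6-pentylphenoxy]-6-[(1S)-1-[(tert-butyldimethylsilyl)oxy]pentyl]-4-hydroxybenzoate
Product: 20 (3S)-3-butyl-7-(2,4-dihydroxy-6-pentylphenoxy)-5-hydroxy-2-benzofuran-1(3H)-one, via triol methyl ester 19 (not isolated)
Conditions: HCl (3 M in MeOH), 40 °C, argon
Reagents that add atoms: none
Why: Acid methanolysis removes both acetals and the silyl ether, and the freed carbinol of 19 closes on the neighbouring ester (5-exo-trig lactonization) by acyl–oxygen bond formation, so the stereocentre is untouched. Its benzylic cation is disfavoured (meta to both ring oxygens, ortho to the ester), so ionization should not compete.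

Step 12
Reactants: 20 (3S)-3-butyl-7-(2,4-dihydroxy-6-pentylphenoxy)-5-hydroxy-2-benzofuran-1(3H)-one
Product: 22 2-(2,4-dihydroxy-6-pentylphenoxy)-4-hydroxy-6-[(1S)-1-hydroxypentyl]benzoic acid, via lithium carboxylate 21 (not isolated)
Conditions: LiOH, THF/H2O (degassed), 0 °C to rt, argon; then 0.5 M HCl to pH 3 at 0 °C, EtOAc
Reagents that add atoms: lithium hydroxide, [Li+].[OH-]
Why: Hydroxide opens the five-membered lactone by acyl–oxygen cleavage, so the stereocentre keeps its configuration; cold acidification to about pH 3 and immediate extraction should give the free hydroxy acid before it can re-close.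

## Compound list

1 | olivetol (5-pentylbenzene-1,3-diol) | CCCCCc1cc(O)cc(O)c1 | starting material
2 | 1,3-bis(methoxymethoxy)-5-pentylbenzene | CCCCCc1cc(OCOC)cc(OCOC)c1 | intermediate
3 | 2-bromo-1,5-bis(methoxymethoxy)-3-pentylbenzene | CCCCCc1cc(OCOC)cc(OCOC)c1Br | intermediate
4 | [2,4-bis(methoxymethoxy)-6-pentylphenyl]lithium | CCCCCc1cc(OCOC)cc(OCOC)c1[Li] | intermediate (not isolated)
5 | dimethyl [2,4-bis(methoxymethoxy)-6-pentylphenyl]boronate | CCCCCc1cc(OCOC)cc(OCOC)c1B(OC)OC | intermediate (not isolated)
6 | 2,4-bis(methoxymethoxy)-6-pentylphenol | CCCCCc1cc(OCOC)cc(OCOC)c1O | intermediate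
7 | triacetic acid lactone (4-hydroxy-6-methyl-2H-pyran-2-one) | CC1=CC(O)=CC(=O)O1 | starting material
8 | 4-bromo-6-methyl-2H-pyran-2-one | CC1=CC(Br)=CC(=O)O1 | intermediate
9 | 4-[2,4-bis(methoxymethoxy)-6-pentylphenoxy]-6-methyl-2H-pyran-2-one | CCCCCc1cc(OCOC)cc(OCOC)c1OC1=CC(=O)OC(C)=C1 | intermediate
10 | L-norleucine ((2S)-2-aminohexanoic acid) | CCCC[C@H](N)C(=O)O | starting material
11 | (2S)-2-hydroxyhexanoic acid | CCCC[C@H](O)C(=O)O | intermediate
12 | (2S)-2-hydroxy-N-methoxy-N-methylhexanamide | CCCC[C@H](O)C(=O)N(C)OC | intermediate
13 | (2S)-2-[(tert-butyldimethylsilyl)oxy]-N-methoxy-N-methylhexanamide | CCCC[C@H](O[Si](C)(C)C(C)(C)C)C(=O)N(C)OC | intermediate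
14 | 6-(lithiomethyl)-4-[2,4-bis(methoxymethoxy)-6-pentylphenoxy]-2H-pyran-2-one | CCCCCc1cc(OCOC)cc(OCOC)c1OC1=CC(=O)OC(C[Li])=C1 | intermediate (not isolated)
15 | 4-[2,4-bis(methoxymethoxy)-6-pentylphenoxy]-6-[(3S)-3-[(tert-butyldimethylsilyl)oxy]-2-oxoheptyl]-2H-pyran-2-one | CCCCCc1cc(OCOC)cc(OCOC)c1OC1=CC(=O)OC(CC(=O)[C@@H](O[Si](C)(C)C(C)(C)C)CCCC)=C1 | intermediate
16 | methyl (2E,8S)-3-[2,4-bis(methoxymethoxy)-6-pentylphenoxy]-8-[(tert-butyldimethylsilyl)oxy]-5,7-dioxododec-2-enoate | CCCCCc1cc(OCOC)cc(OCOC)c1O/C(CC(=O)CC(=O)[C@@H](O[Si](C)(C)C(C)(C)C)CCCC)=C/C(=O)OC | intermediate (not isolated)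
17 | methyl 2-[2,4-bis(methoxymethoxy)-6-pentylphenoxy]-6-[(1S)-1-[(tert-butyldimethylsilyl)oxy]pentyl]-6-hydroxy-4-oxocyclohex-2-ene-1-carboxylate (mixture of ring diastereomers) | COC(=O)C1C(Oc2c(CCCCC)cc(OCOC)cc2OCOC)=CC(=O)CC1(O)[C@@H](O[Si](C)(C)C(C)(C)C)CCCC | intermediate (not isolated)
18 | methyl 2-[2,4-bis(methoxymethoxy)-6-pentylphenoxy]-6-[(1S)-1-[(tert-butyldimethylsilyl)oxy]pentyl]-4-hydroxybenzoate | CCCCCc1cc(OCOC)cc(OCOC)c1Oc1cc(O)cc([C@@H](O[Si](C)(C)C(C)(C)C)CCCC)c1C(=O)OC | intermediate
19 | methyl 2-(2,4-dihydroxy-6-pentylphenoxy)-4-hydroxy-6-[(1S)-1-hydroxypentyl]benzoate | CCCCCc1cc(O)cc(O)c1Oc1cc(O)cc([C@@H](O)CCCC)c1C(=O)OC | intermediate (not isolated)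
20 | (3S)-3-butyl-7-(2,4-dihydroxy-6-pentylphenoxy)-5-hydroxy-2-benzofuran-1(3H)-one | CCCCCc1cc(O)cc(O)c1Oc1cc(O)cc2c1C(=O)O[C@H]2CCCC | intermediate
21 | lithium 2-(2,4-dihydroxy-6-pentylphenoxy)-4-hydroxy-6-[(1S)-1-hydroxypentyl]benzoate | CCCCCc1cc(O)cc(O)c1Oc1cc(O)cc([C@@H](O)CCCC)c1C(=O)[O-].[Li+] | intermediate (not isolated)
22 | 2-(2,4-dihydroxy-6-pentylphenoxy)-4-hydroxy-6-[(1S)-1-hydroxypentyl]benzoic acid | CCCCCc1cc(O)cc(O)c1Oc1cc(O)cc([C@@H](O)CCCC)c1C(=O)O | target

## Step count and risks

Total: 12 steps. Longest linear sequence: 8 steps (1, 2, 3, 5, 9, 10, 11, 12). Steps 4 and 6 to 8 make the two side fragments.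

**Step 10 (key step).**
- What may go wrong: conjugate addition of methoxide at the aryloxy-bearing carbon (C4 of 15 or C3 of 16) followed by loss of the ring A phenoxide; O-cyclization of the diketone enolate onto the same carbon, giving a 4-pyranone; Claisen-mode closure of C6 onto the ester; epimerization alpha to the C7 ketone if ring closure is slow.
- Fallback, setting out from 7 and 13 and returning at 20: the aromatization is run on a pyranone with no leaving group at C4, and ring A is attached afterwards.
  - The dianion of 7 (LiN(iPr)2, 2.2 equiv, THF, −78 °C) is acylated with 13 to give 6-[(3S)-3-[(tert-butyldimethylsilyl)oxy]-2-oxoheptyl]-4-hydroxy-2H-pyran-2-one F1.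
  - Methanolic NaOMe converts F1 by the same ring opening and aldol closure into methyl 2,4-dihydroxy-6-[(1S)-1-[(tert-butyldimethylsilyl)oxy]pentyl]benzoate F2.
  - The non-chelated 4-hydroxyl is protected selectively (MOMCl, 1 equiv, iPr2NEt) as methyl 2-hydroxy-4-(methoxymethoxy)-6-[(1S)-1-[(tert-butyldimethylsilyl)oxy]pentyl]benzoate F3.
  - The chelated 2-hydroxyl is converted (Tf2O, pyridine) into the aryl triflate F4.
  - Palladium-catalysed C–O coupling of F4 with 6 (Pd(OAc)2, 2-(di-tert-butylphosphino)-2',4',6'-triisopropylbiphenyl, K3PO4, toluene, 100 °C) gives the fully protected diaryl ether ester F5.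
  - The acid solvolysis of step 11 takes F5 to 20.

**Step 9.**
- What may go wrong: competing deprotonation at the ring carbons of 9, self-condensation of 14 with unreacted 9, or proton transfer from the amide, leading to low conversion.
- Fallback, setting out from 9 and 13 and returning at 15: aldol addition and oxidation replace the acylation.
  - Amide 13 is reduced (iBu2AlH, THF, −78 °C) to (2S)-2-[(tert-butyldimethylsilyl)oxy]hexanal F6.
  - Anion 14 adds to F6 at −78 °C to give the secondary carbinol F7 as a mixture of epimers at the new centre.
  - 1,1,1-Triacetoxy-1,1-dihydro-1,2-benziodoxol-3(1H)-one (CH2Cl2, NaHCO3) oxidizes F7 to 15.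

**Step 5.**
- What may go wrong: slow substitution by the di-ortho-substituted phenoxide, with attack at C6 or C2 of 8 and ring opening taking over; air oxidation of the electron-rich phenoxide.
- Fallback, setting out from 6 and returning at 9: the C–O bond is made by conjugate addition to an alkynoate and the pyranone is built afterwards.
  - Phenol 6 adds to methyl but-2-ynoate (K2CO3, DMF, 70 °C) to give methyl (2E)-3-[2,4-bis(methoxymethoxy)-6-pentylphenoxy]but-2-enoate F8.
  - γ-Deprotonation (LiN(iPr)2, THF, −78 °C) and addition to acetaldehyde with lactonization in the flask give the 5,6-dihydro-2-pyranone F9. It is racemic at C6, which does not matter.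
  - DDQ (1,4-dioxane, reflux) dehydrogenates F9 to 9.

**Step 12 (with step 11).**
- What may go wrong: re-closure to 20 during acidification; air oxidation of the phenolates in base; in step 11, alkylation of the electron-rich ring A by formaldehyde equivalents set free from the acetals.
- Fallback, setting out from 18 and returning at 22: the carbinol is unmasked last, with fluoride, so that neither 20 nor a mineral-acid step is involved.
  - The hindered methyl ester of 18 is cleaved by SN2 attack at the methyl group (n-PrSLi, DMPU, rt) to give the carboxylic acid F10.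
  - The two acetals are removed with ZnBr2 and n-PrSH (CH2Cl2, 0 °C), which traps the formaldehyde unit and leaves the silyl ether, giving the silyl-protected triol acid F11.
  - Bu4NF buffered with AcOH (THF, 0 °C) removes the silyl group from F11 and releases 22 near pH 5.

## Further compounds

F1 | step 10 | 6-[(3S)-3-[(tert-butyldimethylsilyl)oxy]-2-oxoheptyl]-4-hydroxy-2H-pyran-2-one | CCCC[C@H](O[Si](C)(C)C(C)(C)C)C(=O)CC1=CC(O)=CC(=O)O1
F2 | step 10 | methyl 2,4-dihydroxy-6-[(1S)-1-[(tert-butyldimethylsilyl)oxy]pentyl]benzoate | CCCC[C@H](O[Si](C)(C)C(C)(C)C)c1cc(O)cc(O)c1C(=O)OC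
F3 | step 10 | methyl 2-hydroxy-4-(methoxymethoxy)-6-[(1S)-1-[(tert-butyldimethylsilyl)oxy]pentyl]benzoate | CCCC[C@H](O[Si](C)(C)C(C)(C)C)c1cc(OCOC)cc(O)c1C(=O)OC
F4 | step 10 | methyl 4-(methoxymethoxy)-6-[(1S)-1-[(tert-butyldimethylsilyl)oxy]pentyl]-2-[(trifluoromethanesulfonyl)oxy]benzoate | CCCC[C@H](O[Si](C)(C)C(C)(C)C)c1cc(OCOC)cc(OS(=O)(=O)C(F)(F)F)c1C(=O)OC
F5 | step 10 | methyl 2-[2,4-bis(methoxymethoxy)-6-pentylphenoxy]-4-(methoxymethoxy)-6-[(1S)-1-[(tert-butyldimethylsilyl)oxy]pentyl]benzoate | CCCCCc1cc(OCOC)cc(OCOC)c1Oc1cc(OCOC)cc([C@@H](O[Si](C)(C)C(C)(C)C)CCCC)c1C(=O)OC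
F6 | step 9 | (2S)-2-[(tert-butyldimethylsilyl)oxy]hexanal | CCCC[C@H](O[Si](C)(C)C(C)(C)C)C=O
F7 | step 9 | 4-[2,4-bis(methoxymethoxy)-6-pentylphenoxy]-6-[(3S)-3-[(tert-butyldimethylsilyl)oxy]-2-hydroxyheptyl]-2H-pyran-2-one (mixture of epimers at C2 of the side chain) | CCCCCc1cc(OCOC)cc(OCOC)c1OC1=CC(=O)OC(CC(O)[C@@H](O[Si](C)(C)C(C)(C)C)CCCC)=C1
F8 | step 5 | methyl (2E)-3-[2,4-bis(methoxymethoxy)-6-pentylphenoxy]but-2-enoate | CCCCCc1cc(OCOC)cc(OCOC)c1O/C(C)=C/C(=O)OC
F9 | step 5 | 4-[2,4-bis(methoxymethoxy)-6-pentylphenoxy]-6-methyl-5,6-dihydro-2H-pyran-2-one (racemic) | CCCCCc1cc(OCOC)cc(OCOC)c1OC1=CC(=O)OC(C)C1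
F10 | step 12 | 2-[2,4-bis(methoxymethoxy)-6-pentylphenoxy]-6-[(1S)-1-[(tert-butyldimethylsilyl)oxy]pentyl]-4-hydroxybenzoic acid | CCCCCc1cc(OCOC)cc(OCOC)c1Oc1cc(O)cc([C@@H](O[Si](C)(C)C(C)(C)C)CCCC)c1C(=O)O
F11 | step 12 | 2-(2,4-dihydroxy-6-pentylphenoxy)-6-[(1S)-1-[(tert-butyldimethylsilyl)oxy]pentyl]-4-hydroxybenzoic acid | CCCCCc1cc(O)cc(O)c1Oc1cc(O)cc([C@@H](O[Si](C)(C)C(C)(C)C)CCCC)c1C(=O)O
A1 | alternative 1 | (3S)-3-butyl-7-fluoro-5-(methoxymethoxy)-2-benzofuran-1(3H)-one | COCOc1cc(F)c2C(=O)O[C@@H](CCCC)c2c1
A2 | alternative 1 | (3S)-7-[2,4-bis(methoxymethoxy)-6-pentylphenoxy]-3-butyl-5-(methoxymethoxy)-2-benzofuran-1(3H)-one | CCCCCc1cc(OCOC)cc(OCOC)c1Oc1cc(OCOC)cc2c1C(=O)O[C@H]2CCCC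
A3 | alternative 2 | 2-(ethynyloxy)-1,5-bis(methoxymethoxy)-3-pentylbenzene | C#COc1c(CCCCC)cc(OCOC)cc1OCOC
A4 | alternative 2 | methyl (5S)-5-[(tert-butyldimethylsilyl)oxy]-2-diazo-4-methylidene-3-oxononanoate | COC(=O)C(=[N+]=[N-])C(=O)C(=C)[C@@H](O[Si](C)(C)C(C)(C)C)CCCC
A5 | alternative 2 | methyl (4S)-4-[(tert-butyldimethylsilyl)oxy]-3-methylidene-2-(oxomethylidene)octanoate | COC(=O)C(=C=O)C(=C)[C@@H](O[Si](C)(C)C(C)(C)C)CCCC
A6 | alternative 3 | 3-hydroxy-5-pentylphenyl 2,4-dihydroxy-6-[(1S)-1-[(tert-butyldimethylsilyl)oxy]pentyl]benzoate | CCCCCc1cc(O)cc(OC(=O)c2c(O)cc(O)cc2[C@@H](O[Si](C)(C)C(C)(C)C)CCCC)c1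
A7 | alternative 3 | 3,8-dihydroxy-1-[(1S)-1-[(tert-butyldimethylsilyl)oxy]pentyl]-6-pentyl-11H-dibenzo[b,e][1,4]dioxepin-11-one | CCCCCc1cc(O)cc2OC(=O)c3c(cc(O)cc3[C@@H](O[Si](C)(C)C(C)(C)C)CCCC)Oc12
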